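**Retrosynthetic overview**
- Ring D (N2, C1, C3, C4, C4a, C8a) is closed last, by condensing the C3 amine with an acetyl group on C8a. That acetyl comes from a C8a bromide, placed ortho to a free O8 hydroxyl (para to the O6 ether) and followed by O8 methylation.
- Ring B of the naphthalene (C4a', C5', C6', C7', C8', C8a') carries O5' and the C7' methyl in a 1,3 relation. The strategy rests on this feature: C6' is the enol carbon of an acetyl group on C4a', C7' is the methyl-bearing carbon of a propynyl group on C8a', and a 6-endo-dig closure joins them.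
- The hindered biaryl bond C7–C1' is made earlier, by Negishi coupling at the benzene stage of ring A, which comes from 2'-hydroxy-6'-methoxyacetophenone (iodide at C1', triflate then propyne at C8a').
- Ring C comes from 5-bromoresorcinol. The side chain with C3 (S) comes from the L-alaninol-derived cyclic sulfamidate.
- Ring order: A and C are bought as benzenes, B is formed in the key step, D is formed in the penultimate step.

Key step: step 9

**Remarks on the chemistry**
- Locants: isoquinoline C1–C8a as usual; naphthalene primed, with C1' the biaryl carbon, 4'-OMe, 5'-OH and 7'-Me.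
- The target SMILES defines only C3 (S). The C7–C1' axis is treated as configurationally undefined and no axial control is attempted.
- O8 is carried as a benzyl ether and methylated only after the C8a bromination. A 6-hydroxy-8-methoxy ring would be expected to brominate para to the methoxy group (C5); with O8 free and O6 as its MOM ether, the ortho-hydroxyl and para-ether effects both point to C8a.
- Sulfamidate 4 is taken as a catalogue compound (otherwise two steps from N-Boc-L-alaninol). Propyne is used as a commercial THF solution.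

**Route**

Step 1
Reactants: 1 5-bromobenzene-1,3-diol
Product: 2 3-(benzyloxy)-5-bromophenol
Conditions: BnBr (1.0 equiv), K2CO3 (1.0 equiv), acetone, reflux
Reagents that add atoms: benzyl bromide, BrCc1ccccc1
Why: Williamson etherification with one equivalent of halide should give the monoether of the symmetric diol, separable from recovered diol and the dibenzyl ether.

Step 2
Reactants: 2 3-(benzyloxy)-5-bromophenol
Product: 3 1-(benzyloxy)-3-bromo-5-(methoxymethoxy)benzene
Conditions: MOMCl, i-Pr2NEt, CH2Cl2, 0 → 20 °C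
Reagents that add atoms: chloromethyl methyl ether, COCCl
Why: O-alkylation of the phenol to the MOM acetal, which later directs the metalation and is removed in the acid step.

Step 3
Reactants: 3 1-(benzyloxy)-3-bromo-5-(methoxymethoxy)benzene; 4 tert-butyl (4S)-4-methyl-1,2,3-oxathiazolidine-3-carboxylate 2,2-dioxide
Product: 7 tert-butyl N-[(2S)-1-[3-(benzyloxy)-5-(methoxymethoxy)phenyl]propan-2-yl]carbamate, via arylmagnesium bromide 5 (not isolated), via magnesium N-sulfamate 6 (not isolated)
Conditions: Mg, THF, 45 °C; CuI (10 mol %), 4, THF, −30 → 20 °C; 10 % aq citric acid, 20 °C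
Reagents that add atoms: none
Why: Copper-catalysed ring opening of a cyclic sulfamidate by an aryl Grignard reagent occurs by SN2 attack at the CH2–O carbon, so the stereocentre taken from L-alaninol is untouched and stays (S); mild acid then hydrolyses the N-sulfamate and leaves Boc and MOM in place.

Step 4
Reactants: 8 2'-hydroxy-6'-methoxyacetophenone
Product: 9 1-(2-hydroxy-3-iodo-6-methoxyphenyl)ethan-1-one
Conditions: NIS (1.05 equiv), TFA (10 mol %), MeCN, 0 → 20 °C
Reagents that add atoms: N-iodosuccinimide, O=C1CCC(=O)N1I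
Why: Electrophilic aromatic iodination should go to the carbon that is para to the methoxy group and ortho to the chelated hydroxyl, the position where both donors cooperate best.

Step 5
Reactants: 9 1-(2-hydroxy-3-iodo-6-methoxyphenyl)ethan-1-one
Product: 10 2-acetyl-6-iodo-3-methoxyphenyl trifluoromethanesulfonate
Conditions: Tf2O, pyridine, CH2Cl2, 0 °C
Reagents that add atoms: trifluoromethanesulfonic anhydride, O=S(=O)(OS(=O)(=O)C(F)(F)F)C(F)(F)F
Why: O-sulfonylation of the phenol gives the aryl triflate that later carries the alkyne, while the iodide stays as the more reactive coupling site.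

Step 6
Reactants: 7 tert-butyl N-[(2S)-1-[3-(benzyloxy)-5-(methoxymethoxy)phenyl]propan-2-yl]carbamate; 10 2-acetyl-6-iodo-3-methoxyphenyl trifluoromethanesulfonate
Product: 13 2-acetyl-6-[2-(benzyloxy)-4-[(2S)-2-[(tert-butoxycarbonyl)amino]propyl]-6-(methoxymethoxy)phenyl]-3-methoxyphenyl trifluoromethanesulfonate, via dilithiated arene 11 (not isolated), via arylzinc chloride 12 (not isolated)
Conditions: n-BuLi (2.2 equiv), THF, −78 → 0 °C; ZnCl2 (1.2 equiv), 0 → 20 °C; 10, Pd2(dba)3 (2 mol %), SPhos (8 mol %), THF, 60 °C; aq NH4Cl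
Reagents that add atoms: none
Why: After N–H deprotonation, directed ortho-metalation removes the ring hydrogen flanked by the MOM and benzyl ether oxygens (the future C7), and transmetalation to zinc gives a Negishi partner that tolerates the ketone; zerovalent palladium inserts into the C–I bond in preference to the C–OTf bond, so the triply ortho-substituted biaryl bond forms while the ring is still a benzene.

Step 7
Reactants: 13 2-acetyl-6-[2-(benzyloxy)-4-[(2S)-2-[(tert-butoxycarbonyl)amino]propyl]-6-(methoxymethoxy)phenyl]-3-methoxyphenyl trifluoromethanesulfonate; 14 propyne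
Product: 15 tert-butyl N-[(2S)-1-[4-[3-acetyl-4-methoxy-2-(prop-1-yn-1-yl)phenyl]-3-(benzyloxy)-5-(methoxymethoxy)phenyl]propan-2-yl]carbamate
Conditions: propyne (excess, THF solution), PdCl2(PPh3)2 (5 mol %), CuI (10 mol %), Et3N, DMF, 70 °C, sealed tube
Reagents that add atoms: none
Why: Sonogashira coupling of an aryl triflate; the ortho acetyl group activates the C–OTf bond towards oxidative addition.

Step 8
Reactants: 15 tert-butyl N-[(2S)-1-[4-[3-acetyl-4-methoxy-2-(prop-1-yn-1-yl)phenyl]-3-(benzyloxy)-5-(methoxymethoxy)phenyl]propan-2-yl]carbamate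
Product: 16 tert-butyl N-[(2S)-1-[3-(benzyloxy)-4-[4-methoxy-2-(prop-1-yn-1-yl)-3-[1-(triisopropylsilyloxy)vinyl]phenyl]-5-(methoxymethoxy)phenyl]propan-2-yl]carbamate
Conditions: TIPSOTf (1.3 equiv), Et3N (3 equiv), CH2Cl2, −78 → 0 °C
Reagents that add atoms: triisopropylsilyl trifluoromethanesulfonate, CC(C)[Si](OS(=O)(=O)C(F)(F)F)(C(C)C)C(C)C
Why: Soft enolisation and O-silylation of a methyl ketone with a single enolisable side gives the silyl enol ether; the low temperature and slight excess are chosen to spare the carbamate and the MOM acetal, and TIPS is chosen so that the later naphthyl silyl ether survives carbonate base.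

Step 9
Reactants: 16 tert-butyl N-[(2S)-1-[3-(benzyloxy)-4-[4-methoxy-2-(prop-1-yn-1-yl)-3-[1-(triisopropylsilyloxy)vinyl]phenyl]-5-(methoxymethoxy)phenyl]propan-2-yl]carbamate
Product: 17 tert-butyl N-[(2S)-1-[3-(benzyloxy)-4-[4-methoxy-7-methyl-5-(triisopropylsilyloxy)naphthalen-1-yl]-5-(methoxymethoxy)phenyl]propan-2-yl]carbamate
Conditions: Ph3PAuNTf2 (5 mol %), CH2Cl2, 4 Å MS, 20 °C
Reagents that add atoms: none
Why: Ph3PAuNTf2 (monovalent gold) binds the propynyl triple bond and the enol ether carbon C6' adds anti to gold at the methyl-bearing alkyne carbon C7', giving a silyloxocarbenium vinylgold species; loss of the C6' proton aromatises ring B and protodeauration frees the catalyst with silicon still on O5'. The closest known reaction type is the π-acid-catalysed carbocyclisation of o-alkynylaryl ketone silyl enol ethers to 1-silyloxynaphthalenes. Ring B (C4a', C5', C6', C7', C8', C8a') is closed in the 6-endo-dig mode; the 5-exo-dig alternative at C8' would lead to a non-aromatic alkylidene indene. No stereocentre is formed and C3 is remote and untouched. The step needs carbon rather than oxygen attack and endo rather than exo closure: the silyl cap on oxygen, the ortho geometry and the aromatic product secure both, and the carbamate, MOM and benzyl ether are poor ligands for gold.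

Step 10
Reactants: 17 tert-butyl N-[(2S)-1-[3-(benzyloxy)-4-[4-methoxy-7-methyl-5-(triisopropylsilyloxy)naphthalen-1-yl]-5-(methoxymethoxy)phenyl]propan-2-yl]carbamate
Product: 18 tert-butyl N-[(2S)-1-[3-hydroxy-4-[4-methoxy-7-methyl-5-(triisopropylsilyloxy)naphthalen-1-yl]-5-(methoxymethoxy)phenyl]propan-2-yl]carbamate
Conditions: H2 (1 atm), 10 % Pd/C, EtOAc–EtOH, 20 °C
Reagents that add atoms: none
Why: Hydrogenolysis of the benzyl ether frees O8 alone; the MOM acetal, Boc group, aryl silyl ether and naphthalene are inert under these conditions.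

Step 11
Reactants: 18 tert-butyl N-[(2S)-1-[3-hydroxy-4-[4-methoxy-7-methyl-5-(triisopropylsilyloxy)naphthalen-1-yl]-5-(methoxymethoxy)phenyl]propan-2-yl]carbamate
Product: 19 tert-butyl N-[(2S)-1-[2-bromo-3-hydroxy-4-[4-methoxy-7-methyl-5-(triisopropylsilyloxy)naphthalen-1-yl]-5-(methoxymethoxy)phenyl]propan-2-yl]carbamate
Conditions: NBS (1.0 equiv), i-Pr2NH (10 mol %), CH2Cl2, −78 → 0 °C
Reagents that add atoms: N-bromosuccinimide, O=C1CCC(=O)N1Br
Why: Amine-mediated ortho-bromination of a phenol: C8a is the only free position ortho to the O8 hydroxyl and is also para to the O6 ether, so reagent delivery and both donors direct the halogen to C8a and not to C5.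

Step 12
Reactants: 19 tert-butyl N-[(2S)-1-[2-bromo-3-hydroxy-4-[4-methoxy-7-methyl-5-(triisopropylsilyloxy)naphthalen-1-yl]-5-(methoxymethoxy)phenyl]propan-2-yl]carbamate
Product: 20 tert-butyl N-[(2S)-1-[2-bromo-3-methoxy-4-[4-methoxy-7-methyl-5-(triisopropylsilyloxy)naphthalen-1-yl]-5-(methoxymethoxy)phenyl]propan-2-yl]carbamate
Conditions: MeI (3 equiv), K2CO3, acetone, 40 °C
Reagents that add atoms: iodomethane, CI
Why: Williamson methylation of the acidic ortho-bromophenol installs the C8 methoxy group; the carbamate N–H is not alkylated by carbonate base and the hindered TIPS ether should hold.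

Step 13
Reactants: 20 tert-butyl N-[(2S)-1-[2-bromo-3-methoxy-4-[4-methoxy-7-methyl-5-(triisopropylsilyloxy)naphthalen-1-yl]-5-(methoxymethoxy)phenyl]propan-2-yl]carbamate
Product: 21 tert-butyl N-[(2S)-1-[2-(1-ethoxyvinyl)-3-methoxy-4-[4-methoxy-7-methyl-5-(triisopropylsilyloxy)naphthalen-1-yl]-5-(methoxymethoxy)phenyl]propan-2-yl]carbamate
Conditions: tributyl(1-ethoxyvinyl)stannane (2 equiv), Pd(PPh3)4 (10 mol %), CuI (20 mol %), dioxane, 100 °C
Reagents that add atoms: tributyl(1-ethoxyvinyl)stannane, CCCC[Sn](CCCC)(CCCC)C(=C)OCC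
Why: Stille coupling of the aryl bromide with an α-alkoxyvinylstannane installs a masked acetyl group at C8a without base or fluoride.

Step 14
Reactants: 21 tert-butyl N-[(2S)-1-[2-(1-ethoxyvinyl)-3-methoxy-4-[4-methoxy-7-methyl-5-(triisopropylsilyloxy)naphthalen-1-yl]-5-(methoxymethoxy)phenyl]propan-2-yl]carbamate
Product: 23 (3S)-8-methoxy-7-[4-methoxy-7-methyl-5-(triisopropylsilyloxy)naphthalen-1-yl]-1,3-dimethyl-3,4-dihydroisoquinolin-6-ol, via amino ketone 22 (not isolated)
Conditions: 3 M HCl, MeOH–THF–H2O, 20 → 40 °C; then aq NaHCO3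
Reagents that add atoms: none
Why: Acid hydrolyses the enol ether to the aryl methyl ketone and removes the MOM and Boc groups, and the freed primary amine condenses with the ortho ketone to the six-membered cyclic ketimine (ring D); C3 is not an epimerisable centre and stays (S).

Step 15
Reactants: 23 (3S)-8-methoxy-7-[4-methoxy-7-methyl-5-(triisopropylsilyloxy)naphthalen-1-yl]-1,3-dimethyl-3,4-dihydroisoquinolin-6-ol
Product: 24 (3S)-7-(5-hydroxy-4-methoxy-7-methylnaphthalen-1-yl)-8-methoxy-1,3-dimethyl-3,4-dihydroisoquinolin-6-ol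
Conditions: TBAF (1.2 equiv), THF, 0 °C; aq NH4Cl
Reagents that add atoms: none
Why: Fluoride cleaves the aryl silyl ether and frees the C5' naphthol without touching the imine or the methyl ethers.

**Compound list**
1 | 5-bromobenzene-1,3-diol | Oc1cc(O)cc(Br)c1 | starting material
2 | 3-(benzyloxy)-5-bromophenol | Oc1cc(Br)cc(OCc2ccccc2)c1 | intermediate
3 | 1-(benzyloxy)-3-bromo-5-(methoxymethoxy)benzene | COCOc1cc(Br)cc(OCc2ccccc2)c1 | intermediate
4 | tert-butyl (4S)-4-methyl-1,2,3-oxathiazolidine-3-carboxylate 2,2-dioxide | C[C@H]1COS(=O)(=O)N1C(=O)OC(C)(C)C | starting material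
5 | [3-(benzyloxy)-5-(methoxymethoxy)phenyl]magnesium bromide | COCOc1cc([Mg]Br)cc(OCc2ccccc2)c1 | intermediate
6 | bromomagnesium N-(tert-butoxycarbonyl)-N-[(2S)-1-[3-(benzyloxy)-5-(methoxymethoxy)phenyl]propan-2-yl]sulfamate | COCOc1cc(C[C@H](C)N(C(=O)OC(C)(C)C)S(=O)(=O)[O-])cc(OCc2ccccc2)c1.[Mg+]Br | intermediate
7 | tert-butyl N-[(2S)-1-[3-(benzyloxy)-5-(methoxymethoxy)phenyl]propan-2-yl]carbamate | COCOc1cc(C[C@H](C)NC(=O)OC(C)(C)C)cc(OCc2ccccc2)c1 | intermediate
8 | 2'-hydroxy-6'-methoxyacetophenone | COc1cccc(O)c1C(C)=O | starting material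
9 | 1-(2-hydroxy-3-iodo-6-methoxyphenyl)ethan-1-one | COc1ccc(I)c(O)c1C(C)=O | intermediate
10 | 2-acetyl-6-iodo-3-methoxyphenyl trifluoromethanesulfonate | COc1ccc(I)c(OS(=O)(=O)C(F)(F)F)c1C(C)=O | intermediate
11 | N,C-dilithio derivative of 7 (lithium at the ring carbon between the two ether oxygens) | COCOc1cc(C[C@H](C)N([Li])C(=O)OC(C)(C)C)cc(OCc2ccccc2)c1[Li] | intermediate
12 | arylzinc chloride from 11 (N-lithio carbamate) | COCOc1cc(C[C@H](C)N([Li])C(=O)OC(C)(C)C)cc(OCc2ccccc2)c1[Zn]Cl | intermediate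
13 | 2-acetyl-6-[2-(benzyloxy)-4-[(2S)-2-[(tert-butoxycarbonyl)amino]propyl]-6-(methoxymethoxy)phenyl]-3-methoxyphenyl trifluoromethanesulfonate | COc1ccc(-c2c(OCc3ccccc3)cc(C[C@H](C)NC(=O)OC(C)(C)C)cc2OCOC)c(OS(=O)(=O)C(F)(F)F)c1C(C)=O | intermediate
14 | propyne | CC#C | starting material
15 | tert-butyl N-[(2S)-1-[4-[3-acetyl-4-methoxy-2-(prop-1-yn-1-yl)phenyl]-3-(benzyloxy)-5-(methoxymethoxy)phenyl]propan-2-yl]carbamate | COc1ccc(-c2c(OCc3ccccc3)cc(C[C@H](C)NC(=O)OC(C)(C)C)cc2OCOC)c(C#CC)c1C(C)=O | intermediate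
16 | tert-butyl N-[(2S)-1-[3-(benzyloxy)-4-[4-methoxy-2-(prop-1-yn-1-yl)-3-[1-(triisopropylsilyloxy)vinyl]phenyl]-5-(methoxymethoxy)phenyl]propan-2-yl]carbamate | CC#Cc1c(-c2c(OCc3ccccc3)cc(C[C@H](C)NC(=O)OC(C)(C)C)cc2OCOC)ccc(OC)c1C(=C)O[Si](C(C)C)(C(C)C)C(C)C | intermediate
17 | tert-butyl N-[(2S)-1-[3-(benzyloxy)-4-[4-methoxy-7-methyl-5-(triisopropylsilyloxy)naphthalen-1-yl]-5-(methoxymethoxy)phenyl]propan-2-yl]carbamate | Cc1cc(O[Si](C(C)C)(C(C)C)C(C)C)c2c(OC)ccc(-c3c(OCc4ccccc4)cc(C[C@H](C)NC(=O)OC(C)(C)C)cc3OCOC)c2c1 | intermediate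
18 | tert-butyl N-[(2S)-1-[3-hydroxy-4-[4-methoxy-7-methyl-5-(triisopropylsilyloxy)naphthalen-1-yl]-5-(methoxymethoxy)phenyl]propan-2-yl]carbamate | Cc1cc(O[Si](C(C)C)(C(C)C)C(C)C)c2c(OC)ccc(-c3c(O)cc(C[C@H](C)NC(=O)OC(C)(C)C)cc3OCOC)c2c1 | intermediate
19 | tert-butyl N-[(2S)-1-[2-bromo-3-hydroxy-4-[4-methoxy-7-methyl-5-(triisopropylsilyloxy)naphthalen-1-yl]-5-(methoxymethoxy)phenyl]propan-2-yl]carbamate | Cc1cc(O[Si](C(C)C)(C(C)C)C(C)C)c2c(OC)ccc(-c3c(O)c(Br)c(C[C@H](C)NC(=O)OC(C)(C)C)cc3OCOC)c2c1 | intermediate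
20 | tert-butyl N-[(2S)-1-[2-bromo-3-methoxy-4-[4-methoxy-7-methyl-5-(triisopropylsilyloxy)naphthalen-1-yl]-5-(methoxymethoxy)phenyl]propan-2-yl]carbamate | Cc1cc(O[Si](C(C)C)(C(C)C)C(C)C)c2c(OC)ccc(-c3c(OC)c(Br)c(C[C@H](C)NC(=O)OC(C)(C)C)cc3OCOC)c2c1 | intermediate
21 | tert-butyl N-[(2S)-1-[2-(1-ethoxyvinyl)-3-methoxy-4-[4-methoxy-7-methyl-5-(triisopropylsilyloxy)naphthalen-1-yl]-5-(methoxymethoxy)phenyl]propan-2-yl]carbamate | Cc1cc(O[Si](C(C)C)(C(C)C)C(C)C)c2c(OC)ccc(-c3c(OC)c(C(=C)OCC)c(C[C@H](C)NC(=O)OC(C)(C)C)cc3OCOC)c2c1 | intermediate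
22 | 1-[2-[(2S)-2-aminopropyl]-4-hydroxy-6-methoxy-5-[4-methoxy-7-methyl-5-(triisopropylsilyloxy)naphthalen-1-yl]phenyl]ethan-1-one | Cc1cc(O[Si](C(C)C)(C(C)C)C(C)C)c2c(OC)ccc(-c3c(OC)c(C(C)=O)c(C[C@H](C)N)cc3O)c2c1 | intermediate
23 | (3S)-8-methoxy-7-[4-methoxy-7-methyl-5-(triisopropylsilyloxy)naphthalen-1-yl]-1,3-dimethyl-3,4-dihydroisoquinolin-6-ol | COc1c2c(cc(O)c1-c1ccc(OC)c3c(O[Si](C(C)C)(C(C)C)C(C)C)cc(C)cc13)C[C@H](C)N=C2C | intermediate
24 | (3S)-7-(5-hydroxy-4-methoxy-7-methylnaphthalen-1-yl)-8-methoxy-1,3-dimethyl-3,4-dihydroisoquinolin-6-ol | COc1c2c(cc(O)c1-c1ccc(OC)c3c(O)cc(C)cc13)C[C@H](C)N=C2C | target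

**Step count and risks**
Total steps: 15. Longest linear sequence: 13 (steps 1–3 and 6–15).

Steps most likely to fail:

1. Step 9 (gold cyclisation). Adventitious acid may strip silicon from the enol ether before cyclisation, and the regenerated ketone would then close through oxygen to an isochromenylium species instead of through carbon; catalyst binding by the carbamate could also slow turnover. Fallback, setting out from 15: carbonyl-assisted hydration of the alkyne (Ph3PAuNTf2, wet dioxane, 60 °C; the acetyl oxygen attacks the methyl-bearing alkyne carbon and water opens the pyrylium) should give the 1,5-diketone F1. Intramolecular aldol condensation (KOH, EtOH, 20 °C; the aryl ketone enolate attacks the aliphatic ketone, then dehydration and enolisation) should give the naphthol F2. Silylation (TIPSCl, imidazole, DMF) comes back to the route at 17.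

2. Step 11 (bromination). Electrophilic attack may spread to C5 (para to the O8 hydroxyl) or to the electron-rich silyloxynaphthalene, and a second bromination may follow. Fallback, setting out from 18: ortho-specific formylation of the phenol (MgCl2, Et3N, paraformaldehyde, MeCN, reflux) should give the salicylaldehyde F3, which can only form at C8a. Methylation (MeI, K2CO3, DMF) gives the methoxy aldehyde F4; MeMgBr (2.5 equiv, THF, −78 → 0 °C) gives the secondary carbinol F5 as an epimer mixture; Dess–Martin periodinane (NaHCO3, CH2Cl2) gives the methyl ketone F6. The acid treatment of step 14 applied to F6 comes back to the route at 23 (through 22). This path also bypasses the Stille coupling of step 13.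

3. Step 7 (alkynylation of the triflate). Oxidative addition into a triflate flanked by the acetyl group and the di-ortho-substituted aryl ring may be slow, leaving room for S–O cleavage of the triflate to the phenol and for oxidative alkyne dimerisation. Fallback, setting out from 8 and inverting the order of the two couplings: chlorination (NCS, TFA cat., MeCN, 40 °C; same site as the iodination) gives the chlorophenol F7. Triflation (Tf2O, pyridine) gives the chloro triflate F8. Sonogashira coupling with propyne at this much less hindered triflate (PdCl2(PPh3)2, CuI, Et3N, DMF; the chloride is inert) gives the chloro alkynyl ketone F9. Negishi coupling of the zinc reagent 12 with the aryl chloride F9 (Pd2(dba)3, XPhos, THF, 65 °C) comes back to the route at 15.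

**Further compounds**
F1 | step 9 | tert-butyl N-[(2S)-1-[4-[3-acetyl-4-methoxy-2-(2-oxopropyl)phenyl]-3-(benzyloxy)-5-(methoxymethoxy)phenyl]propan-2-yl]carbamate | COc1ccc(-c2c(OCc3ccccc3)cc(C[C@H](C)NC(=O)OC(C)(C)C)cc2OCOC)c(CC(C)=O)c1C(C)=O
F2 | step 9 | tert-butyl N-[(2S)-1-[3-(benzyloxy)-4-(5-hydroxy-4-methoxy-7-methylnaphthalen-1-yl)-5-(methoxymethoxy)phenyl]propan-2-yl]carbamate | Cc1cc(O)c2c(OC)ccc(-c3c(OCc4ccccc4)cc(C[C@H](C)NC(=O)OC(C)(C)C)cc3OCOC)c2c1
F3 | step 11 | tert-butyl N-[(2S)-1-[2-formyl-3-hydroxy-4-[4-methoxy-7-methyl-5-(triisopropylsilyloxy)naphthalen-1-yl]-5-(methoxymethoxy)phenyl]propan-2-yl]carbamate | Cc1cc(O[Si](C(C)C)(C(C)C)C(C)C)c2c(OC)ccc(-c3c(O)c(C=O)c(C[C@H](C)NC(=O)OC(C)(C)C)cc3OCOC)c2c1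
F4 | step 11 | tert-butyl N-[(2S)-1-[2-formyl-3-methoxy-4-[4-methoxy-7-methyl-5-(triisopropylsilyloxy)naphthalen-1-yl]-5-(methoxymethoxy)phenyl]propan-2-yl]carbamate | Cc1cc(O[Si](C(C)C)(C(C)C)C(C)C)c2c(OC)ccc(-c3c(OC)c(C=O)c(C[C@H](C)NC(=O)OC(C)(C)C)cc3OCOC)c2c1
F5 | step 11 | tert-butyl N-[(2S)-1-[2-(1-hydroxyethyl)-3-methoxy-4-[4-methoxy-7-methyl-5-(triisopropylsilyloxy)naphthalen-1-yl]-5-(methoxymethoxy)phenyl]propan-2-yl]carbamate (carbinol epimers) | Cc1cc(O[Si](C(C)C)(C(C)C)C(C)C)c2c(OC)ccc(-c3c(OC)c(C(C)O)c(C[C@H](C)NC(=O)OC(C)(C)C)cc3OCOC)c2c1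
F6 | step 11 | tert-butyl N-[(2S)-1-[2-acetyl-3-methoxy-4-[4-methoxy-7-methyl-5-(triisopropylsilyloxy)naphthalen-1-yl]-5-(methoxymethoxy)phenyl]propan-2-yl]carbamate | Cc1cc(O[Si](C(C)C)(C(C)C)C(C)C)c2c(OC)ccc(-c3c(OC)c(C(C)=O)c(C[C@H](C)NC(=O)OC(C)(C)C)cc3OCOC)c2c1
F7 | step 7 | 1-(3-chloro-2-hydroxy-6-methoxyphenyl)ethan-1-one | COc1ccc(Cl)c(O)c1C(C)=O
F8 | step 7 | 2-acetyl-6-chloro-3-methoxyphenyl trifluoromethanesulfonate | COc1ccc(Cl)c(OS(=O)(=O)C(F)(F)F)c1C(C)=O
F9 | step 7 | 1-[3-chloro-6-methoxy-2-(prop-1-yn-1-yl)phenyl]ethan-1-one | COc1ccc(Cl)c(C#CC)c1C(C)=O
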